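**Retrosynthetic overview**
1. Target 13 ⇒ alcohol 10 + angelic acid 11, by the C8–O ester bond (last step).
2. 10 ⇒ enal 7, by C8–C9 allylboration (sets C8) and then cross-metathesis to the prenyl terminus.
3. 7 ⇒ acetate 5, by allylic chlorination of the isopropenyl methyl and N-oxide oxidation.
4. 5 ⇒ cis-epoxy ketone 2, by C6–O bond formation (enolate hydroxylation and acetylation, trans to both neighbours).
5. 2 ⇒ (R)-carvone 1, by the key C–O step, a catalyst-controlled cis epoxidation. The cyclohexanone ring comes from carvone; the oxirane is the only ring made (step 1).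

Numbering used below: ring as in carvone (C1 = C=O, C2 = C–CH3, C3 = oxirane CH, C5 bears the side chain, C6 = CH–OAc); side chain C7 (bearing =CH2), C8 (CH–O), C9 to C11.

The cinchona amine in step 1 is the pseudoenantiomer that delivers oxygen to the C3 face syn to the isopropenyl group; which of the two does so is to be established on the first run.

**Step 1**
Reactants: 1 (R)-(−)-carvone
Product: 2 cis-carvone epoxide (1S,4R,6S)-1-methyl-4-(prop-1-en-2-yl)-7-oxabicyclo[4.1.0]heptan-2-one
Conditions: 9-amino-9-deoxy-epi-quinine or 9-amino-9-deoxy-epi-quinidine (10 mol%, the appropriate pseudoenantiomer to give 2), CF3CO2H (20 mol%), 50% aq H2O2 (1.5 equiv), 1,4-dioxane, 40 °C, 48 h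
Reagents that add atoms: hydrogen peroxide, OO
Why: Proposed new method: a catalyst-controlled cis-selective Weitz–Scheffer epoxidation in which the primary amine condenses with the enone to an iminium ion, the protonated quinuclidine hydrogen-bonds H2O2 and delivers it to the C3 face syn to the isopropenyl group, and the β-hydroperoxy enamine closes on the proximal oxygen with loss of water to form the oxirane and set C2 and C3 against the substrate's trans preference under HOO−; the closest known reaction is the cinchona primary-amine-salt-catalysed asymmetric epoxidation of 2-unsubstituted cyclohexenones with aqueous H2O2, not yet shown on a 2-methyl enone carrying a ring stereocentre in the mismatched sense.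

**Step 2**
Reactants: 2 cis-carvone epoxide
Product: 5 (1S,3S,4S,6S)-1-methyl-2-oxo-4-(prop-1-en-2-yl)-7-oxabicyclo[4.1.0]heptan-3-yl acetate, via sodium enolate 3 (not isolated), via sodium alkoxide 4 (not isolated)
Conditions: NaN(SiMe3)2 (1.1 equiv), THF, −78 °C; 2-(phenylsulfonyl)-3-phenyloxaziridine (1.3 equiv), −78 °C; Ac2O (3 equiv), −78 to 0 °C
Reagents that add atoms: 2-(phenylsulfonyl)-3-phenyloxaziridine, O=S(=O)(N1OC1c1ccccc1)c1ccccc1; acetic anhydride, CC(=O)OC(C)=O
Why: Deprotonation can only occur at C6 (the other α-carbon is the quaternary oxirane carbon), and the Davis enolate hydroxylation delivers oxygen to the face anti to both the adjacent isopropenyl group and the cis oxirane, giving the trans C6 alkoxide that is O-acetylated in the same flask.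

**Step 3**
Reactants: 5 acetoxy epoxy ketone
Product: 6 (1S,3S,4S,6S)-4-(3-chloroprop-1-en-2-yl)-1-methyl-2-oxo-7-oxabicyclo[4.1.0]heptan-3-yl acetate
Conditions: Ca(OCl)2, CO2 (dry ice), CH2Cl2/H2O, 0 °C
Reagents that add atoms: calcium hypochlorite, [Ca+2].[O-]Cl.[O-]Cl
Why: HOCl generated in the two-phase system effects the ene-type allylic chlorination of the electron-rich 1,1-disubstituted alkene (established on carvone itself), while the epoxy ketone and acetate are inert and no stereocentre is touched.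

**Step 4**
Reactants: 6 allylic chloride
Product: 7 (1S,3S,4S,6S)-1-methyl-2-oxo-4-(3-oxoprop-1-en-2-yl)-7-oxabicyclo[4.1.0]heptan-3-yl acetate
Conditions: N-methylmorpholine N-oxide (4 equiv), NaI (0.2 equiv), 4 Å MS, MeCN, 23 °C
Reagents that add atoms: N-methylmorpholine N-oxide, C[N+]1([O-])CCOCC1
Why: The N-oxide oxygen displaces the primary allylic halide and the alkoxyammonium salt fragments to the enal and the amine (N-oxide oxidation of an activated halide, a Kornblum-type process), under conditions mild enough for the α-acetoxy epoxy ketone.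

**Step 5**
Reactants: 7 enal
Product: 9 (1S,3S,4S,6S)-4-[(3S)-3-hydroxyhexa-1,5-dien-2-yl]-1-methyl-2-oxo-7-oxabicyclo[4.1.0]heptan-3-yl acetate, via diisopinocampheylborinate 8 (not isolated)
Conditions: (−)-Ipc2B(allyl) (from (+)-α-pinene, Mg-salt-free, 1.2 equiv), Et2O, −78 °C; then pH 7 buffer (NaH2PO4/Na2HPO4), MeOH, 30% H2O2, 0 °C
Reagents that add atoms: (−)-B-allyldiisopinocampheylborane, C=CCB([C@@H]1C[C@@H]2C[C@H]([C@H]1C)C2(C)C)[C@@H]1C[C@@H]2C[C@H]([C@H]1C)C2(C)C
Why: Brown asymmetric allylboration through a chair Zimmerman–Traxler transition state, in which the aldehyde reacts far faster than the hindered ketone at −78 °C and the (+)-α-pinene-derived reagent adds allyl to the aldehyde Si face, setting the (S) carbinol centre C8 under reagent control.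

**Step 6**
Reactants: 9 homoallylic alcohol
Product: 10 (1S,3S,4S,6S)-4-[(3S)-3-hydroxy-6-methylhepta-1,5-dien-2-yl]-1-methyl-2-oxo-7-oxabicyclo[4.1.0]heptan-3-yl acetate
Conditions: second-generation Grubbs catalyst RuCl2(=CHPh)(H2IMes)(PCy3) (5 mol%), 2-methylbut-2-ene/CH2Cl2 (1:1), 40 °C, sealed tube
Reagents that add atoms: 2-methylbut-2-ene, CC=C(C)C
Why: Olefin cross-metathesis of the monosubstituted alkene with excess 2-methylbut-2-ene installs the isopropylidene terminus, while the hindered 1,1-disubstituted alkene and all stereocentres are untouched.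

**Step 7**
Reactants: 10 prenyl alcohol; 11 angelic acid (Z)-2-methylbut-2-enoic acid
Product: 13 (3S)-2-[(1S,3S,4S,6S)-4-acetoxy-6-methyl-5-oxo-7-oxabicyclo[4.1.0]heptan-3-yl]-6-methylhepta-1,5-dien-3-yl (Z)-2-methylbut-2-enoate (CNP0150645.2), via mixed anhydride 12 (not isolated)
Conditions: 11 (3 equiv), 2,4,6-trichlorobenzoyl chloride (3 equiv), Et3N (3 equiv), toluene, 23 °C, 2 h; then 10, 80 °C, 24 h
Reagents that add atoms: none
Why: Yamaguchi-type mixed-anhydride esterification run without DMAP and without free amine at the heating stage, in which the alcohol attacks the less hindered angeloyl carbonyl to form the C8–O ester bond with retention at C8 and without Z-to-E isomerisation to the tiglate.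

**Compound list**
1 | (R)-(−)-carvone | C=C(C)[C@@H]1CC=C(C)C(=O)C1 | starting material
2 | cis-carvone epoxide, (1S,4R,6S)-1-methyl-4-(prop-1-en-2-yl)-7-oxabicyclo[4.1.0]heptan-2-one (oxirane cis to isopropenyl) | C=C(C)[C@@H]1C[C@@H]2O[C@]2(C)C(=O)C1 | intermediate
3 | sodium enolate of 2 (C1–C6 enolate) | C=C(C)[C@@H]1C[C@@H]2O[C@]2(C)C([O-])=C1.[Na+] | intermediate
4 | sodium alkoxide of the trans C6-hydroxy ketone | C=C(C)[C@@H]1C[C@@H]2O[C@]2(C)C(=O)[C@H]1[O-].[Na+] | intermediate
5 | (1S,3S,4S,6S)-1-methyl-2-oxo-4-(prop-1-en-2-yl)-7-oxabicyclo[4.1.0]heptan-3-yl acetate (OAc trans to isopropenyl and to the oxirane) | C=C(C)[C@@H]1C[C@@H]2O[C@]2(C)C(=O)[C@H]1OC(C)=O | intermediate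
6 | (1S,3S,4S,6S)-4-(3-chloroprop-1-en-2-yl)-1-methyl-2-oxo-7-oxabicyclo[4.1.0]heptan-3-yl acetate | C=C(CCl)[C@@H]1C[C@@H]2O[C@]2(C)C(=O)[C@H]1OC(C)=O | intermediate
7 | (1S,3S,4S,6S)-1-methyl-2-oxo-4-(3-oxoprop-1-en-2-yl)-7-oxabicyclo[4.1.0]heptan-3-yl acetate | C=C(C=O)[C@@H]1C[C@@H]2O[C@]2(C)C(=O)[C@H]1OC(C)=O | intermediate
8 | diisopinocampheylborinate ester of 9 | C=C([C@H](CC=C)OB([C@@H]3C[C@@H]4C[C@H]([C@H]3C)C4(C)C)[C@@H]3C[C@@H]4C[C@H]([C@H]3C)C4(C)C)[C@@H]1C[C@@H]2O[C@]2(C)C(=O)[C@H]1OC(C)=O | intermediate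
9 | (1S,3S,4S,6S)-4-[(3S)-3-hydroxyhexa-1,5-dien-2-yl]-1-methyl-2-oxo-7-oxabicyclo[4.1.0]heptan-3-yl acetate | C=C([C@H](CC=C)O)[C@@H]1C[C@@H]2O[C@]2(C)C(=O)[C@H]1OC(C)=O | intermediate
10 | (1S,3S,4S,6S)-4-[(3S)-3-hydroxy-6-methylhepta-1,5-dien-2-yl]-1-methyl-2-oxo-7-oxabicyclo[4.1.0]heptan-3-yl acetate | C=C([C@H](CC=C(C)C)O)[C@@H]1C[C@@H]2O[C@]2(C)C(=O)[C@H]1OC(C)=O | intermediate
11 | angelic acid, (Z)-2-methylbut-2-enoic acid | C/C=C(/C)C(=O)O | starting material
12 | angelic 2,4,6-trichlorobenzoic anhydride | C/C=C(/C)C(=O)OC(=O)c1c(Cl)cc(Cl)cc1Cl | intermediate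
13 | CNP0150645.2, (3S)-2-[(1S,3S,4S,6S)-4-acetoxy-6-methyl-5-oxo-7-oxabicyclo[4.1.0]heptan-3-yl]-6-methylhepta-1,5-dien-3-yl (Z)-2-methylbut-2-enoate | C=C([C@H](CC=C(C)C)OC(=O)/C(C)=C\C)[C@@H]1C[C@@H]2O[C@]2(C)C(=O)[C@H]1OC(C)=O | target

**Totals**
Total step count: 7. Longest linear sequence: 7 steps, from (R)-carvone 1.

**Three steps most likely to fail**

Step 1 (the proposed new reaction). Iminium formation with the 2-methyl enone may be slow, and the catalyst may not fully override the substrate's bias, leaving trans epoxide to be separated. The fallback uses known chemistry, sets out from 1 and comes back at 2. Luche reduction of 1 (NaBH4, CeCl3·7H2O, MeOH, 0 °C) gives (1R,5R)-cis-carveol F1. Hydroxyl-directed epoxidation of F1 (VO(acac)2 cat., t-BuOOH, CH2Cl2, 0 to 23 °C) spares the isopropenyl group and gives the all-cis epoxy alcohol F2. Dess–Martin periodinane (NaHCO3, CH2Cl2) oxidises F2 to 2. This costs two extra steps.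

Step 4. Displacement by the N-oxide may be slow, and the 2-substituted acrolein 7 can be lost by amine addition or oligomerisation. The fallback sets out from 5 and comes back at 7, bypassing 6. Selenium dioxide allylic hydroxylation of the isopropenyl methyl (SeO2 0.5 equiv, t-BuOOH, CH2Cl2, 23 °C) gives the allylic alcohol F3, and MnO2 in CH2Cl2 oxidises F3 to 7. The step count is unchanged.

Step 7. Acylation of the hindered allylic alcohol may be sluggish, and some angelate may isomerise to tiglate. The fallback sets out from 10 and comes back at 13 by building the Z-alkene on the ester instead of transferring it. Alcohol 10 is esterified with 2-[bis(2,2,2-trifluoroethoxy)phosphoryl]propanoic acid (EDC, DMAP, CH2Cl2) to give the phosphonate ester F4. Still–Gennari olefination of F4 with acetaldehyde (KN(SiMe3)2 1.0 equiv, 18-crown-6, THF, −78 °C) gives the Z-trisubstituted ester 13. This costs one extra step.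

**Further compounds**
F1 | step 1 | (1R,5R)-cis-carveol, (1R,5R)-2-methyl-5-(prop-1-en-2-yl)cyclohex-2-en-1-ol | C=C(C)[C@@H]1CC=C(C)[C@H](O)C1
F2 | step 1 | all-cis epoxy alcohol, (1R,2R,4S,6S)-1-methyl-4-(prop-1-en-2-yl)-7-oxabicyclo[4.1.0]heptan-2-ol | C=C(C)[C@@H]1C[C@@H]2O[C@]2(C)[C@H](O)C1
F3 | step 4 | (1S,3S,4S,6S)-4-(3-hydroxyprop-1-en-2-yl)-1-methyl-2-oxo-7-oxabicyclo[4.1.0]heptan-3-yl acetate | C=C(CO)[C@@H]1C[C@@H]2O[C@]2(C)C(=O)[C@H]1OC(C)=O
F4 | step 7 | 2-[bis(2,2,2-trifluoroethoxy)phosphoryl]propanoate ester of 10 (mixture of epimers at the phosphonate α-carbon) | C=C([C@H](CC=C(C)C)OC(=O)C(C)P(=O)(OCC(F)(F)F)OCC(F)(F)F)[C@@H]1C[C@@H]2O[C@]2(C)C(=O)[C@H]1OC(C)=O
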